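**Plan**

1. Retrosynthesis: the MOM ether is removed last. Ring B (C1' benzofuranyl, C2'/C6' prenyl, C3'/C5' oxygen, C4' H) is taken back to a 3-methoxycyclohex-2-enone and then to a cyclohexane-1,3-dione. The C2'–prenyl bond is cut as an alkylation at an ester-bearing carbon whose CO2Me is later lost.
2. The dione ring is cut at C1'–C2' (Michael) and C3'–C4' (Claisen) into dimethyl malonate and an α-prenyl enone. The enone is cut at its C1'=C6' double bond into a benzofuran-2-carbaldehyde and a prenylated ketophosphonate. The furan ring is cut at O1–C2 and C2–C3 into 2,4-dihydroxybenzaldehyde and ethyl bromoacetate.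
3. Forward order: the furan ring is annulated first, olefination joins the prenyl ketone chain, and the Michael–Claisen step closes ring B as a saturated dione. Then follow the second prenylation, decarboxylation, O-methylation, dehydrogenation to the arene and deprotection.
4. Enabling feature: C1' of ring B, wedged between the prenyl-bearing carbons C2'/C6' and C2 of the benzofuran, can be an sp3 enone β-carbon before aromatization. The meta-related oxygens at C3' and C5' are the two carbonyls of a cyclohexane-1,3-dione.
5. Stereochemistry: the target has no stereocentre. The ring stereocentres of the intermediates are racemic, settle trans to the benzofuranyl group under thermodynamic or steric control, and vanish on aromatization.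

Key step: step 7

Remark: all chiral intermediates are racemic. The SMILES show one enantiomer with the expected relative configuration; single-centre racemates and diastereomer mixtures are written without descriptors. The 1,3-diones are drawn in the diketo form although they should exist largely as enols.

**Step 1**
Reactants: 1 2,4-dihydroxybenzaldehyde
Product: 2 2-hydroxy-4-(methoxymethoxy)benzaldehyde
Conditions: MOMCl (1.05 equiv), K2CO3, acetone, 0 °C to rt
Reagents that add atoms: chloromethyl methyl ether (MOMCl), COCCl
Why: Williamson-type O-alkylation in which the 4-OH reacts selectively because the 2-OH is held in a hydrogen bond to the aldehyde and is the poorer nucleophile.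

**Step 2**
Reactants: 2 2-hydroxy-4-(methoxymethoxy)benzaldehyde; 3 ethyl bromoacetate
Product: 5 ethyl 6-(methoxymethoxy)-1-benzofuran-2-carboxylate, via aryloxyacetate 4 (not isolated)
Conditions: K2CO3, DMF, 90 °C
Reagents that add atoms: none
Why: Williamson O-alkylation of the remaining phenol followed by intramolecular aldol condensation of the ester α-carbon onto the ortho aldehyde and dehydration (Rap–Stoermer-type benzofuran annulation), driven by aromatization of the furan ring.

**Step 3**
Reactants: 5 ethyl 6-(methoxymethoxy)-1-benzofuran-2-carboxylate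
Product: 6 [6-(methoxymethoxy)-1-benzofuran-2-yl]methanol
Conditions: LiAlH4, THF, 0 °C; then H2O, 15% aq. NaOH
Reagents that add atoms: none
Why: Hydride reduction of the ester to the primary alcohol, to which the MOM acetal and the benzofuran are inert.

**Step 4**
Reactants: 6 [6-(methoxymethoxy)-1-benzofuran-2-yl]methanol
Product: 7 6-(methoxymethoxy)-1-benzofuran-2-carbaldehyde
Conditions: MnO2 (excess), CH2Cl2, rt
Reagents that add atoms: none
Why: MnO2 oxidizes the activated furan-2-yl (benzylic-type) carbinol selectively to the aldehyde without over-oxidation.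

**Step 5**
Reactants: 8 diethyl (2-oxopropyl)phosphonate; 9 prenyl bromide (1-bromo-3-methylbut-2-ene)
Product: 10 diethyl (6-methyl-2-oxohept-5-en-3-yl)phosphonate (racemic)
Conditions: NaH, THF, 0 °C; then 9, 0 °C to rt
Reagents that add atoms: none
Why: SN2 C-alkylation of the stabilized β-ketophosphonate anion with a reactive allylic bromide, the standard way to α-substituted Horner–Wadsworth–Emmons reagents; a slight excess of 8 should suppress dialkylation.

**Step 6**
Reactants: 10 diethyl (6-methyl-2-oxohept-5-en-3-yl)phosphonate; 7 6-(methoxymethoxy)-1-benzofuran-2-carbaldehyde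
Product: 11 (3E)-3-{[6-(methoxymethoxy)-1-benzofuran-2-yl]methylidene}-6-methylhept-5-en-2-one
Conditions: NaH, THF, 0 °C; then 7, 0 °C to reflux
Reagents that add atoms: none
Why: Horner–Wadsworth–Emmons olefination of a non-enolizable heteroaryl aldehyde, expected to give mainly the E enone (aryl trans to acetyl); the geometry is not critical because both isomers lead to the same Michael adduct.

**Step 7**
Reactants: 11 (3E)-3-{[6-(methoxymethoxy)-1-benzofuran-2-yl]methylidene}-6-methylhept-5-en-2-one; 12 dimethyl malonate
Product: 14 racemic all-trans methyl 2-[6-(methoxymethoxy)-1-benzofuran-2-yl]-3-(3-methylbut-2-en-1-yl)-4,6-dioxocyclohexane-1-carboxylate, via Michael adduct 13 (not isolated)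
Conditions: NaOMe (1.5 equiv), 12 (1.5 equiv), MeOH, reflux; then AcOH to pH 5, 0 °C
Reagents that add atoms: none
Why: Methoxide deprotonates 12 and the malonate anion adds reversibly to the β-carbon of enone 11 (Michael addition, C2'–C1' bond) to give adduct 13, whose ketone enolate equilibrates to the terminal methyl enolate and attacks one of the two equivalent ester groups (Claisen condensation, C4'–C3' bond). Ring B closes in a 6-(enolexo)-exo-trig mode, the only closure open to the substrate because the internal enolate could reach an ester only through a four-membered ring. The closest known reaction type is the dimedone-type synthesis of 5-substituted cyclohexane-1,3-diones from enones and malonates. The step needs conjugate addition and cyclization to win over retro-Michael cleavage at a hindered trisubstituted enone, and this is secured because the acidic 1,3-dione product is deprotonated by methoxide and so withdrawn from every equilibrium. The three new stereocentres form as a racemate under thermodynamic control: the ester-bearing C1 and the prenyl-bearing C3 are epimerizable α-carbons and should settle trans to the benzofuranyl group at C2 (all equatorial), and all three are erased later. The retained ester marks C2' for the second prenylation.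

**Step 8**
Reactants: 14 racemic all-trans methyl 2-[6-(methoxymethoxy)-1-benzofuran-2-yl]-3-(3-methylbut-2-en-1-yl)-4,6-dioxocyclohexane-1-carboxylate; 9 prenyl bromide
Product: 15 methyl 2-[6-(methoxymethoxy)-1-benzofuran-2-yl]-1,3-bis(3-methylbut-2-en-1-yl)-4,6-dioxocyclohexane-1-carboxylate (racemic; both prenyl groups trans to the benzofuranyl group)
Conditions: LiN(iPr)2 (2.3 equiv), THF–DMPU, −78 to −30 °C; then 9 (1.05 equiv), −78 to 0 °C; AcOH quench
Reagents that add atoms: none
Why: Dianion alkylation of a β-dicarbonyl system (Harris–Weiler type): the first equivalent of base forms the dione enolate, the second removes the hydrogen at the carbon flanked by ester and ketone, and this more basic carbanion is alkylated by the allylic bromide from the face opposite to the neighbouring benzofuranyl group, which sets the quaternary centre.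

**Step 9**
Reactants: 15 methyl 2-[6-(methoxymethoxy)-1-benzofuran-2-yl]-1,3-bis(3-methylbut-2-en-1-yl)-4,6-dioxocyclohexane-1-carboxylate
Product: 17 all-trans 5-[6-(methoxymethoxy)-1-benzofuran-2-yl]-4,6-bis(3-methylbut-2-en-1-yl)cyclohexane-1,3-dione, via carboxylic acid 16 (not isolated)
Conditions: LiCl, DMSO–H2O, 140 °C
Reagents that add atoms: none
Why: Krapcho dealkoxycarbonylation, in which chloride cleaves the ester by SN2 attack at the methyl group (insensitive to the hindrance at the quaternary carbon) and the β-keto carboxylate loses CO2; protonation of the epimerizable α-carbon should place the prenyl group trans to the aryl group.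

**Step 10**
Reactants: 17 all-trans 5-[6-(methoxymethoxy)-1-benzofuran-2-yl]-4,6-bis(3-methylbut-2-en-1-yl)cyclohexane-1,3-dione
Product: 18 all-trans 3-methoxy-5-[6-(methoxymethoxy)-1-benzofuran-2-yl]-4,6-bis(3-methylbut-2-en-1-yl)cyclohex-2-en-1-one (racemic)
Conditions: Me3SiCHN2, MeOH–toluene, 0 °C to rt
Reagents that add atoms: (trimethylsilyl)diazomethane, C[Si](C)(C)C=[N+]=[N-]
Why: O-methylation of the acidic enol (a vinylogous acid) by the diazoalkane in methanol; because the dione is symmetrically substituted, methylation at either oxygen gives the same racemic enol ether.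

**Step 11**
Reactants: 18 all-trans 3-methoxy-5-[6-(methoxymethoxy)-1-benzofuran-2-yl]-4,6-bis(3-methylbut-2-en-1-yl)cyclohex-2-en-1-one
Product: 19 3-methoxy-5-[6-(methoxymethoxy)-1-benzofuran-2-yl]-4,6-bis(3-methylbut-2-en-1-yl)-6-(phenylselanyl)cyclohex-2-en-1-one (racemic; selenium trans to the benzofuranyl group)
Conditions: LiN(iPr)2, THF, −78 °C; then PhSeBr (1.0 equiv), −78 °C
Reagents that add atoms: benzeneselenenyl bromide, Br[Se]c1ccccc1
Why: Kinetic α'-deprotonation of the vinylogous ester (Stork–Danheiser regiochemistry) and α-selenenylation of the cross-conjugated enolate, which outpaces addition of the selenenyl bromide to the prenyl double bonds at −78 °C and should occur anti to the adjacent benzofuranyl group so that selenium ends up cis to H5.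

**Step 12**
Reactants: 19 3-methoxy-5-[6-(methoxymethoxy)-1-benzofuran-2-yl]-4,6-bis(3-methylbut-2-en-1-yl)-6-(phenylselanyl)cyclohex-2-en-1-one
Product: 22 5-methoxy-3-[6-(methoxymethoxy)-1-benzofuran-2-yl]-2,4-bis(3-methylbut-2-en-1-yl)phenol, via selenoxide 20 (not isolated), via cyclohexadienone 21 (not isolated)
Conditions: 30% aq. H2O2, pyridine, CH2Cl2, 0 °C to rt
Reagents that add atoms: none
Why: Oxidation at selenium and selenoxide syn-elimination toward the cis ring hydrogen at C5 give the cross-conjugated cyclohexa-2,5-dienone, which tautomerizes to the phenol under the pyridine buffer, the gain of aromaticity making the sequence irreversible.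

**Step 13**
Reactants: 22 5-methoxy-3-[6-(methoxymethoxy)-1-benzofuran-2-yl]-2,4-bis(3-methylbut-2-en-1-yl)phenol
Product: 23 2-[3-hydroxy-5-methoxy-2,6-bis(3-methylbut-2-en-1-yl)phenyl]-1-benzofuran-6-ol (CNP0324103.0)
Conditions: 3 M aq. HCl, MeOH, rt
Reagents that add atoms: none
Why: Acid-catalysed acetal exchange with methanol removes the MOM group; dilute acid at room temperature is chosen so that the ortho-prenyl phenol should not cyclize to a chroman.

**Compound list**

1 | 2,4-dihydroxybenzaldehyde | O=Cc1ccc(O)cc1O | starting material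
2 | 2-hydroxy-4-(methoxymethoxy)benzaldehyde | COCOc1ccc(C=O)c(O)c1 | intermediate
3 | ethyl bromoacetate | CCOC(=O)CBr | starting material
4 | ethyl 2-[2-formyl-5-(methoxymethoxy)phenoxy]acetate (not isolated) | CCOC(=O)COc1cc(OCOC)ccc1C=O | intermediate
5 | ethyl 6-(methoxymethoxy)-1-benzofuran-2-carboxylate | CCOC(=O)c1cc2ccc(OCOC)cc2o1 | intermediate
6 | [6-(methoxymethoxy)-1-benzofuran-2-yl]methanol | COCOc1ccc2cc(CO)oc2c1 | intermediate
7 | 6-(methoxymethoxy)-1-benzofuran-2-carbaldehyde | COCOc1ccc2cc(C=O)oc2c1 | intermediate
8 | diethyl (2-oxopropyl)phosphonate | CCOP(=O)(CC(C)=O)OCC | starting material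
9 | prenyl bromide (1-bromo-3-methylbut-2-ene) | CC(C)=CCBr | starting material
10 | diethyl (6-methyl-2-oxohept-5-en-3-yl)phosphonate (racemic) | CCOP(=O)(OCC)C(CC=C(C)C)C(C)=O | intermediate
11 | (3E)-3-{[6-(methoxymethoxy)-1-benzofuran-2-yl]methylidene}-6-methylhept-5-en-2-one | CC(=O)/C(CC=C(C)C)=C/c1cc2ccc(OCOC)cc2o1 | intermediate
12 | dimethyl malonate | COC(=O)CC(=O)OC | starting material
13 | dimethyl 2-{2-acetyl-1-[6-(methoxymethoxy)-1-benzofuran-2-yl]-5-methylhex-4-en-1-yl}propanedioate (diastereomer mixture, not isolated) | COC(=O)C(C(=O)OC)C(c1cc2ccc(OCOC)cc2o1)C(CC=C(C)C)C(C)=O | intermediate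
14 | methyl 2-[6-(methoxymethoxy)-1-benzofuran-2-yl]-3-(3-methylbut-2-en-1-yl)-4,6-dioxocyclohexane-1-carboxylate (racemic, all-trans: CO2Me and prenyl both trans to the benzofuranyl group) | COC(=O)[C@H]1C(=O)CC(=O)[C@@H](CC=C(C)C)[C@@H]1c1cc2ccc(OCOC)cc2o1 | intermediate
15 | methyl 2-[6-(methoxymethoxy)-1-benzofuran-2-yl]-1,3-bis(3-methylbut-2-en-1-yl)-4,6-dioxocyclohexane-1-carboxylate (racemic; both prenyl groups trans to the benzofuranyl group, CO2Me cis) | COC(=O)[C@]1(CC=C(C)C)C(=O)CC(=O)[C@@H](CC=C(C)C)[C@@H]1c1cc2ccc(OCOC)cc2o1 | intermediate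
16 | 2-[6-(methoxymethoxy)-1-benzofuran-2-yl]-1,3-bis(3-methylbut-2-en-1-yl)-4,6-dioxocyclohexane-1-carboxylic acid (racemic, configuration as in 15, not isolated) | OC(=O)[C@]1(CC=C(C)C)C(=O)CC(=O)[C@@H](CC=C(C)C)[C@@H]1c1cc2ccc(OCOC)cc2o1 | intermediate
17 | 5-[6-(methoxymethoxy)-1-benzofuran-2-yl]-4,6-bis(3-methylbut-2-en-1-yl)cyclohexane-1,3-dione (all-trans: both prenyl groups trans to the benzofuranyl group) | O=C1CC(=O)[C@@H](CC=C(C)C)[C@H](c2cc3ccc(OCOC)cc3o2)[C@H]1CC=C(C)C | intermediate
18 | 3-methoxy-5-[6-(methoxymethoxy)-1-benzofuran-2-yl]-4,6-bis(3-methylbut-2-en-1-yl)cyclohex-2-en-1-one (racemic, all-trans) | COC1=CC(=O)[C@@H](CC=C(C)C)[C@H](c2cc3ccc(OCOC)cc3o2)[C@H]1CC=C(C)C | intermediate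
19 | 3-methoxy-5-[6-(methoxymethoxy)-1-benzofuran-2-yl]-4,6-bis(3-methylbut-2-en-1-yl)-6-(phenylselanyl)cyclohex-2-en-1-one (racemic; Se trans to the benzofuranyl group) | COC1=CC(=O)[C@@](CC=C(C)C)([Se]c2ccccc2)[C@H](c2cc3ccc(OCOC)cc3o2)[C@H]1CC=C(C)C | intermediate
20 | selenoxide of 19: 6-(benzeneseleninyl)-3-methoxy-5-[6-(methoxymethoxy)-1-benzofuran-2-yl]-4,6-bis(3-methylbut-2-en-1-yl)cyclohex-2-en-1-one (mixture at selenium, not isolated) | COC1=CC(=O)[C@@](CC=C(C)C)([Se](=O)c2ccccc2)[C@H](c2cc3ccc(OCOC)cc3o2)[C@H]1CC=C(C)C | intermediate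
21 | 3-methoxy-5-[6-(methoxymethoxy)-1-benzofuran-2-yl]-4,6-bis(3-methylbut-2-en-1-yl)cyclohexa-2,5-dien-1-one (racemic, not isolated) | COC1=CC(=O)C(CC=C(C)C)=C(c2cc3ccc(OCOC)cc3o2)C1CC=C(C)C | intermediate
22 | 5-methoxy-3-[6-(methoxymethoxy)-1-benzofuran-2-yl]-2,4-bis(3-methylbut-2-en-1-yl)phenol | COc1cc(O)c(CC=C(C)C)c(-c2cc3ccc(OCOC)cc3o2)c1CC=C(C)C | intermediate
23 | 2-[3-hydroxy-5-methoxy-2,6-bis(3-methylbut-2-en-1-yl)phenyl]-1-benzofuran-6-ol | COc1cc(O)c(CC=C(C)C)c(-c2cc3ccc(O)cc3o2)c1CC=C(C)C | target

**Step count and risks**

Total step count: 13. Longest linear sequence: 12 steps (steps 1–4 and 6–13); step 5 prepares the phosphonate branch.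

Steps most likely to fail:

Step 7. The conjugate addition to the α-substituted, β-heteroaryl enone is reversible and sterically retarded. Methoxide may instead remove a doubly allylic hydrogen of the prenyl CH2 and move the double bond out of conjugation, so that ring closure stalls. The fallback sets out from 7 and comes back at 15; it keeps the Michael–Claisen ring closure but brings in both prenyl groups afterwards. Claisen–Schmidt condensation of 7 with acetone (aq. NaOH) should give the unhindered enone (E)-4-[6-(methoxymethoxy)-1-benzofuran-2-yl]but-3-en-2-one F1. NaOMe and 12 in methanol should convert it, by way of the Michael adduct dimethyl 2-{1-[6-(methoxymethoxy)-1-benzofuran-2-yl]-3-oxobutyl}propanedioate F2, into methyl trans-2-[6-(methoxymethoxy)-1-benzofuran-2-yl]-4,6-dioxocyclohexane-1-carboxylate F3. Dianion formation with LiN(iPr)2 and alkylation with 9 at the ester-bearing carbon should give methyl 2-[6-(methoxymethoxy)-1-benzofuran-2-yl]-1-(3-methylbut-2-en-1-yl)-4,6-dioxocyclohexane-1-carboxylate F4. Its second dianion can form only at the ring methylene next to the aryl-bearing carbon, and prenylation there with 9 should deliver 15.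

Step 8. Dianion formation may be incomplete, or the congested tertiary carbanion may react slowly, so that the monoanion is alkylated at oxygen or at the carbon between the two carbonyl groups. The fallback sets out from 14 and comes back at 17; it removes the ester first so that the alkylated carbon is secondary. Saponification of 14 (aq. NaOH, MeOH; then pH 4, 50 °C) should give all-trans 2-[6-(methoxymethoxy)-1-benzofuran-2-yl]-3-(3-methylbut-2-en-1-yl)-4,6-dioxocyclohexane-1-carboxylic acid F5. This loses CO2 to give trans-5-[6-(methoxymethoxy)-1-benzofuran-2-yl]-4-(3-methylbut-2-en-1-yl)cyclohexane-1,3-dione F6. Its dianion (LiN(iPr)2, THF–DMPU, −78 °C) should form by kinetic removal of a hydrogen from the unsubstituted ring methylene rather than from the prenyl-bearing methine, and alkylation with 9 should give 17.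

Step 12. Oxidation may spread from selenium to the trisubstituted double bonds of the prenyl groups. A selenoxide whose selenium was delivered cis to the benzofuran has no syn ring hydrogen and would eliminate into the side chain. The fallback sets out from 18 and comes back at 22. Enolization of 18 with LiN(iPr)2 and trapping with Me3SiCl should give the silyl dienol ether trimethyl{[5-methoxy-3-[6-(methoxymethoxy)-1-benzofuran-2-yl]-2,4-bis(3-methylbut-2-en-1-yl)cyclohexa-1,5-dien-1-yl]oxy}silane F7. Pd(OAc)2 (palladium diacetate, divalent palladium) in MeCN at rt (Saegusa–Ito oxidation) should then give dienone 21 through a palladium enolate that can reach the ring hydrogen from either face and needs no peroxide, and 21 tautomerizes to 22.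

**Further compounds**

F1 | step 7 | (E)-4-[6-(methoxymethoxy)-1-benzofuran-2-yl]but-3-en-2-one | CC(=O)/C=C/c1cc2ccc(OCOC)cc2o1
F2 | step 7 | dimethyl 2-{1-[6-(methoxymethoxy)-1-benzofuran-2-yl]-3-oxobutyl}propanedioate (racemic, not isolated) | COC(=O)C(C(=O)OC)C(CC(C)=O)c1cc2ccc(OCOC)cc2o1
F3 | step 7 | methyl trans-2-[6-(methoxymethoxy)-1-benzofuran-2-yl]-4,6-dioxocyclohexane-1-carboxylate (racemic) | COC(=O)[C@H]1C(=O)CC(=O)C[C@@H]1c1cc2ccc(OCOC)cc2o1
F4 | step 7 | methyl 2-[6-(methoxymethoxy)-1-benzofuran-2-yl]-1-(3-methylbut-2-en-1-yl)-4,6-dioxocyclohexane-1-carboxylate (racemic; prenyl trans to the benzofuranyl group) | COC(=O)[C@]1(CC=C(C)C)C(=O)CC(=O)C[C@@H]1c1cc2ccc(OCOC)cc2o1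
F5 | step 8 | all-trans 2-[6-(methoxymethoxy)-1-benzofuran-2-yl]-3-(3-methylbut-2-en-1-yl)-4,6-dioxocyclohexane-1-carboxylic acid (racemic, not isolated) | OC(=O)[C@H]1C(=O)CC(=O)[C@@H](CC=C(C)C)[C@@H]1c1cc2ccc(OCOC)cc2o1
F6 | step 8 | trans-5-[6-(methoxymethoxy)-1-benzofuran-2-yl]-4-(3-methylbut-2-en-1-yl)cyclohexane-1,3-dione (racemic) | O=C1CC(=O)[C@@H](CC=C(C)C)[C@H](c2cc3ccc(OCOC)cc3o2)C1
F7 | step 12 | trimethyl{[5-methoxy-3-[6-(methoxymethoxy)-1-benzofuran-2-yl]-2,4-bis(3-methylbut-2-en-1-yl)cyclohexa-1,5-dien-1-yl]oxy}silane (racemic; 3,4-trans) | COC1=CC(O[Si](C)(C)C)=C(CC=C(C)C)[C@H](c2cc3ccc(OCOC)cc3o2)[C@H]1CC=C(C)C
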